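(The numbers in the tables are simulated from invented constants, noise included.)

A closed, stirred vessel holds free monomer and initiator at a set temperature, and monomer passes into chains; spring, winter, autumn and summer share one charge and differ in their heat, while alpha, beta and zeta are earlier runs with charges of their own.

| flask | free monomer | initiator | temperature | remark | time |
|---|---|---|---|---|---|
| alpha | 0.20 M | 5.6 mM | 45 °C | run made earlier |  |
| beta | 0.20 M | 8.8 mM | 75 °C | run made earlier |  |
| zeta | 0.40 M | 4 mM | 45 °C | run made earlier |  |
| spring | 0.20 M | 4.0 mM | 50 °C |  | 3.0 d |
| winter | 0.20 M | 4.0 mM | 75 °C |  | 3.0 d |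
| autumn | 0.20 M | 4.0 mM |  | at 100 °C until 20 h, from then on at 50 °C | 3.0 d |
| summer | 0.20 M | 4.0 mM | 100 °C |  | 3.0 d |

alpha run (percent of the free monomer charged)

| time / d | monomer in chains / % | free monomer / % |
|---|---|---|
| 0.417 | 5.5 | 59.4 |
| 1.04 | 15.9 | 25.4 |
| 2.08 | 20.9 | 5.4 |
| 3.00 | 22.8 | 3.1 |

beta run (percent of the free monomer charged)

| time / h | monomer in chains / % | free monomer / % |
|---|---|---|
| 3.00 | 15.5 | 1.7 |
| 8.00 | 14.9 | 1.0 |
| 15.0 | 16.0 | 0 |
| 20.0 | 16.0 | 0 |

zeta run (percent of the free monomer charged)

| time / d | monomer in chains / % | free monomer / % |
|---|---|---|
| 0.417 | 8.6 | 57.0 |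
| 1.04 | 20.3 | 21.4 |
| 2.08 | 23.3 | 4.4 |
| 3.00 | 27.1 | 1.6 |

(each reading ± 1 percentage point)

- the earlier runs were read with a standard deviation of 1 percentage point

- which flask leads in amount of monomer in chains, in percent of the free monomer charged ("all alike" within 1.5 percentage points) (spring / winter / autumn / summer / all alike)
- how much monomer in chains is there at the end, in percent of the free monomer charged: spring
- how much monomer in chains is there at the end, in percent of the free monomer charged: winter
- how much monomer in chains is there at the end, in percent of the free monomer charged: autumn
- how much monomer in chains is there at the end, in percent of the free monomer charged: summer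

Two chemists read these runs differently. The first reckons by speed: beta had 15.5 % in chains at 3.00 h and alpha 5.5 % at 0.417 d, so beta, though it held more initiator, made chains about ten times as fast, and since alpha's chains were still climbing at its last reading, he expects summer, at 100 °C, to lead.

The second reckons by what remains to be used. From alpha's 25.4 % of free monomer at 1.04 d she reads a half-life of 0.526 d, and from beta's 1.7 % at 3.00 h one of 0.510 h, both carrying the scatter of their readings. Alpha's 3.00 d thus holds 5.70 half-lives, and this half-life count n, the time a flask has divided by the half-life of its free monomer, is her measure, since free monomer that falls first-order is halved with each unit of n.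

Winter, at beta's temperature, has a count of 141, and beta shows what such a count means: its chains read 15.5 % at the first reading and 16.0 % at the last, below alpha's 22.8 % despite more initiator. Once n is large, she argues, the chain figure is a share of the charge, a selectivity, and not a matter of time. Autumn's hot stretch of 20 h is far longer than beta's half-life, and its heat is greater than beta's, so she gives autumn summer's figure.

The count yields no percentage by itself. The forecast, on her side, rests on its own ground, that “The final yield is therefore set by the branching ratio”: spring leads, with 19.5 % for spring, 13.5 % for winter, and 9.3 % for autumn and for summer alike.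

The flasks give 17.4 % for spring, 10.0 % for winter, 5.92 % for autumn and 5.92 % for summer, so spring leads, as forecast, and summer trails it.

    2 initiator ⇌ resting dimer (K = 2400 /M, k = 36.0 /M/h, Ea = 80.0 kJ/mol, ΔH = −31.0 kJ/mol)
    free monomer → uncatalysed product (k = 0.0780 /h, Ea = 102 kJ/mol)
    free monomer + living end → monomer in chains + living end, rate k3*[living end]*[free monomer] (k = 12.0 /M/h, Ea = 79.0 kJ/mol)
    free monomer + initiator → living end + monomer in chains (k = 0.730 /M/h, Ea = 89.0 kJ/mol)
    (constants at 50 °C)

In spring at 0.297 d, free monomer passed into uncatalysed product 4.5 times as fast as into monomer in chains, and 0.078 % of the free monomer stood at the end beside 82.5 % of uncatalysed product, which makes a count of 10.3 in the 3.0 d, more than the 5.70 read for alpha. The repeat of spring at 25 °C kept 74.6 % of its free monomer, a count of only 0.422, and there the first chemist's view holds, for that colder flask trails spring with 5.06 % in chains.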